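A small charge, 0.80 M of solid substrate beside 0.640 M of partner, must dissolve before it can become target.

solid substrate 0.80 M; partner 0.640 M; time 30 min

    solid substrate ⇌ dissolved substrate, rate k1*(cs1 - [dissolved substrate]) while solid is left; crystals form when [dissolved substrate] > cs1 (cs1 = 0.46 M, k1 = 0.050 min⁻¹)
    dissolved substrate + partner → target (k2 = 0.36 M⁻¹ min⁻¹)
    2 dissolved substrate → side product (k3 = 0.50 M⁻¹ min⁻¹)
    solid product ⇌ target, rate k4*(cs4 - [target]) while solid is left; crystals form when [target] > cs4 (cs4 = 0.38 M, k4 = 9.8 min⁻¹)
    2 solid substrate → self-condensation product (k5 = 0.013 M⁻¹ min⁻¹)

- in percentages every species weighs as the solid substrate in it: one side product or self-condensation product counts as two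
- for target the solid product is counted in
- a step written with two of one species runs at k times the square of its concentration and takes two of it each time
- as a solid, counted per litre of solution: solid substrate, solid product
- at the start none of the solid substrate is in solution
- run time (flask): 30 min

- grey: doubling the dissolution coefficient of step 1, all else as stated
- teal: doubling the solubility in step 1, all else as stated
- ochre: doubling the dissolution coefficient of step 4, all else as stated
- blue: doubling the amount of partner, all else as stated

* target and solid product together at 30 min, in percent of the solid substrate charged
* the change that raises the amount of target and solid product together at 30 min, in percent of the solid substrate charged most ("none" if none brings more than 2 percentage points) (grey / teal / ochre / blue / none)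
* amount of target and solid product together at 30 min, in percent of the solid substrate charged, after ochre

Dissolved substrate has two exits: partner takes it to target, or a second dissolved substrate takes it to side product. So we ask how much enters solution and what share of it reaches target.

Into an empty solution, the feed would bring 0.690 M by 30 min, which is 86.2% of the charge. We assume the solid lasts and leave self-condensation aside. Partner falls as target forms, so we guess that target receives half of that ceiling, which puts partner at 0.467 M on average.

Next we suppose that c(dissolved substrate) soon stops rising, a quasi-steady state in which inflow equals the outflow by both exits. Inflow is the dissolution coefficient times the gap to solubility. Solving that balance gives c(dissolved substrate) = 0.0777 M.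

The capture share, the rate of loss to target over the rate of loss by both exits, is 68.4%. We reckon the inflow over the run at 0.573 M. Taking away what stays dissolved and applying the share leaves 0.339 M of target, or 42.4%.

That is less than the solubility of target, 0.38 M, so we expect no crystals, and ochre should leave 42.4% unchanged. With partner doubled, the same reckoning puts c(dissolved substrate) at 0.0465 M, which gives a share of 89.6% and about 64.2%. We commit to blue on that figure, leaving grey and teal unreckoned.

The forecast says 43%, blue, and 43% after ochre, on the ground that “doubling partner both captures dissolved substrate faster and suppresses that side reaction”.

The simulation gives 42.4%, 42.4% after ochre, and blue as the best change, with a gain of 20 percentage points against 7.4 points for grey and 7.2 points for teal.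

In this flask, dissolved substrate left by the exit through partner at 2.3 times the rate of its other exit at 14.5 min, a capture share of 69.7%. At 30.0 min the ratio was 1.2, a share of 54.5%, so our 68.4% lies between the two.

For the neighbour flask charged with 0.38 M of partner, the same reckoning gives a capture share of 42.4% and a yield of 23.1%. The simulation of that neighbour gives 28.4%.

The numbers were chosen freely; the rest is arithmetic.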